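Alder cannot have stalled for want of left-handed substrate: 40 % of the charge still stands as left-handed substrate at 40.0 min. The rate has fallen for another cause, and two times describe that.

| flask | left-handed substrate | right-handed substrate | reagent | free catalyst | racemization catalyst | remark | time |
|---|---|---|---|---|---|---|---|
| alder | 0.30 M | 0.30 M | 0.90 M | 2.4 mM | 0.15 mM | run made earlier |  |
| maple | 0.30 M | 0.30 M | 0.90 M | 48 mM | 0.15 mM | run made earlier |  |
| north-east | 0.30 M | 0.30 M | 0.900 M | 2.0 mM | 0.15 mM |  | 80 min |
| south | 0.30 M | 0.30 M | 0.900 M | 4.0 mM | 0.15 mM |  | 80 min |
| west | 0.30 M | 0.30 M | 0.900 M | 8.0 mM | 0.15 mM |  | 80 min |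
| north | 0.30 M | 0.30 M | 0.900 M | 15 mM | 0.15 mM |  | 80 min |
| east | 0.30 M | 0.30 M | 0.900 M | 30 mM | 0.15 mM |  | 80 min |

| run | time / min | left-handed product / % | left-handed substrate / % |
|---|---|---|---|
| alder | 2.50 | 1 | 50 |
| alder | 8.00 | 4 | 49 |
| alder | 15.0 | 4 | 46 |
| alder | 20.0 | 9 | 44 |
| alder | 30.0 | 9 | 40 |
| alder | 40.0 | 9 | 40 |
| maple | 2.50 | 22 | 29 |
| maple | 8.00 | 38 | 14 |
| maple | 15.0 | 46 | 6 |
| maple | 20.0 | 44 | 7 |
| maple | 30.0 | 51 | 5 |
| maple | 40.0 | 52 | 3 |

(each reading ± 1.5 percentage points)

- free catalyst is single-handed; left-handed substrate and right-handed substrate are mirror images of each other, charged as a racemate, each of them at the stated concentration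
- "hardly changes" means that all values lie within two and a half points (for a concentration: within two and a half percent of the largest)

* amount of left-handed product at the end, in percent of the left-handed substrate and right-handed substrate together charged for north-east, south, west, north, east, in this order
* how the row runs (falls all the way / rises all the way / rises, then falls / hardly changes / falls, then rises)

The first time is the resolution time τ, the pseudo-first-order time of left-handed substrate at the starting rate. Maple takes left-handed substrate from half of the charge to 29 % in 2.50 min, which gives a reading:

τ(maple) = t / ln(0.5 / left-handed substrate) = 4.59 min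

τ scales inversely with c(free catalyst), so alder has τ = 91.8 min. The second time follows from alder's final reading:

T = τ(alder) · ln(0.5 / left-handed substrate) = 20.5 min

T is the effective time: the time a flask held at its starting rate needs for the conversion it really reaches. This reckoning sets racemization aside, takes T as common to the row, and gives

left-handed product = 0.5 · (1 − exp(−T/τ)).

The ratio T/τ grows with c(free catalyst), so the row rises, from 8.48 % in north-east to 46.9 % in east. Alder's readings end at half of the 80 min allowed, so this T counts nothing gained afterwards.

The forecast gives 8 %, 14.5 %, 24 %, 35 % and 47 %, a row that rises all the way, on the ground that “by 80 min everything has stopped”.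

The flasks give 11.7 %, 20.2 %, 31.6 %, 42.7 % and 52.4 %: the row rises all the way.

    reagent + free catalyst + left-handed substrate → free catalyst + left-handed product (k = 6.60 L² mol⁻² min⁻¹)
    reagent + free catalyst + right-handed substrate → free catalyst + right-handed product (k = 0.0810 L² mol⁻² min⁻¹)
    left-handed substrate + racemization catalyst ⇌ right-handed substrate + racemization catalyst, rate k3*[racemization catalyst]*[left-handed substrate] forward; the back reaction follows from the equilibrium constant (k = 3900 L mol⁻¹ min⁻¹)
    2 racemization catalyst ⇌ resting dimer, settled at all times (K = 9.80 × 10⁷ L mol⁻¹)
    2 reagent → self-condensation product (k = 0.0490 L mol⁻¹ min⁻¹)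

East at 80.0 min holds 99.4 % of its racemization catalyst as resting dimer, and this parking is a part of what holds its yield down: without it east ends at 71.1 %, not 52.4 %. North-east's left-handed product corresponds to an effective time of 29.4 min, longer than the 20.5 min from alder. Carried to north, this effective time gives 43.2 % of left-handed product, and north stands at 42.7 %.

The runs are calculated for an exercise, and the scatter is random.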